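In the dihydronaphthalene (C1 diaryl methine, C2 bearing CH2OAc, C3 bearing CHO, C4 vinyl CH), ring B is cut at C1–C2 and C3–C4. C1 and C4 hang on the adjacent ring-A carbons C8a and C4a, as the two exocyclic carbons of an o-quinodimethane do, and C2–C3 with its CH2OAc and CHO groups is (E)-4-acetoxybut-2-enal. UV irradiation of a 2-benzylbenzaldehyde (8-OMe in place, both phenols as TIPS ethers) generates the hydroxy-o-quinodimethane. Its titanium TADDOLate-templated endo [4+2] addition to the enal closes ring B, forms both C–C bonds and sets the trans C1/C2 centres (plus transient C3 and C4) in one operation. Dehydration across C3–C4 and desilylation finish the synthesis.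

Key step: step 9

Assumption: the sense of induction of the titanium TADDOLate with this acyclic enal cannot be predicted with certainty; the ligand enantiomer that furnishes 17 in a pilot run is the one used.

Step 1
Reactants: 1 2-methoxybenzene-1,3-diol
Product: 3 2,4-dihydroxy-3-methoxybenzaldehyde, via aryl iminium chloride 2 (not isolated)
Conditions: POCl3, DMF, MeCN, 0 °C → rt; then H2O, 50 °C
Reagents that add atoms: N,N-dimethylformamide CN(C)C=O; water O
Why: Vilsmeier–Haack formylation: the chloroiminium ion attacks the ring position para to one hydroxyl and ortho to the other (C4 and C6 of 1 are equivalent), the iminium group then deactivates the ring against a second attack, and hydrolysis of 2 releases the aldehyde with the methyl ether already on the future C8 oxygen, so no phenol has to be methylated selectively later.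

Step 2
Reactants: 3 2,4-dihydroxy-3-methoxybenzaldehyde
Product: 4 2-hydroxy-3-methoxy-4-[(triisopropylsilyl)oxy]benzaldehyde
Conditions: TIPSCl (1.05 equiv), imidazole, CH2Cl2, 0 °C → rt
Reagents that add atoms: chlorotriisopropylsilane CC(C)[Si](Cl)(C(C)C)C(C)C
Why: Site-selective silyl ether formation: the 2-OH is hydrogen-bonded to the formyl group and flanked on both sides, so the more acidic and more accessible 4-OH reacts, and TIPS is chosen because an aryl silyl ether para to a formyl group must survive the later nucleophilic and Lewis-acidic steps.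

Step 3
Reactants: 4 2-hydroxy-3-methoxy-4-[(triisopropylsilyl)oxy]benzaldehyde
Product: 5 2-formyl-6-methoxy-5-[(triisopropylsilyl)oxy]phenyl trifluoromethanesulfonate
Conditions: Tf2O, pyridine, CH2Cl2, −10 → 0 °C
Reagents that add atoms: trifluoromethanesulfonic anhydride O=S(=O)(OS(=O)(=O)C(F)(F)F)C(F)(F)F
Why: Sulfonylation of the chelated phenol to the aryl triflate, a routine conversion of salicylaldehydes that turns the C2 oxygen into a cross-coupling handle without touching the aldehyde or the silyl ether.

Step 4
Reactants: 6 vanillin (4-hydroxy-3-methoxybenzaldehyde)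
Product: 7 3-methoxy-4-[(triisopropylsilyl)oxy]benzaldehyde
Conditions: TIPSCl, imidazole, DMF, rt
Reagents that add atoms: chlorotriisopropylsilane CC(C)[Si](Cl)(C(C)C)C(C)C
Why: Standard silyl ether formation on the only hydroxyl group of vanillin.

Step 5
Reactants: 7 3-methoxy-4-[(triisopropylsilyl)oxy]benzaldehyde
Product: 8 {3-methoxy-4-[(triisopropylsilyl)oxy]phenyl}methanol
Conditions: NaBH4, MeOH/THF, 0 °C
Reagents that add atoms: none
Why: Borohydride reduction of the aryl aldehyde to the benzylic alcohol, which the hindered aryl TIPS ether should tolerate at 0 °C.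

Step 6
Reactants: 8 {3-methoxy-4-[(triisopropylsilyl)oxy]phenyl}methanol
Product: 10 [4-(chloromethyl)-2-methoxyphenoxy]triisopropylsilane, via benzylic chlorosulfite 9 (not isolated)
Conditions: SOCl2, pyridine, CH2Cl2, 0 °C
Reagents that add atoms: thionyl chloride O=S(Cl)Cl
Why: Deoxychlorination with thionyl chloride through the chlorosulfite, which collapses readily at an electron-rich benzylic carbon, while pyridine traps HCl and so protects the silyl ether.

Step 7
Reactants: 10 [4-(chloromethyl)-2-methoxyphenoxy]triisopropylsilane; 5 2-formyl-6-methoxy-5-[(triisopropylsilyl)oxy]phenyl trifluoromethanesulfonate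
Product: 12 3-methoxy-2-{3-methoxy-4-[(triisopropylsilyl)oxy]benzyl}-4-[(triisopropylsilyl)oxy]benzaldehyde, via benzylzinc chloride 11 (not isolated)
Conditions: activated Zn dust, LiCl, THF, 25 °C; then 5, Pd(OAc)2 (2 mol %), SPhos (4 mol %), THF, 25 → 45 °C
Reagents that add atoms: none
Why: Negishi cross-coupling: LiCl-assisted zinc insertion into the benzylic chloride gives a zinc reagent that adds to aldehydes only sluggishly, and Pd/SPhos should couple it with the formyl-activated aryl triflate despite its two ortho substituents, forming the ArCH2–Ar bond of the diarylmethane.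

Step 8
Reactants: 13 (Z)-but-2-ene-1,4-diyl diacetate; 14 (E)-but-2-enal (crotonaldehyde, excess)
Product: 15 (E)-4-acetoxybut-2-enal
Conditions: Hoveyda–Grubbs II (2 mol %), CH2Cl2, 40 °C
Reagents that add atoms: none
Why: Olefin cross-metathesis between a symmetrical allylic diacetate and an enal, in which both halves of 13 are used, but-2-ene escapes and the conjugated product should form as the thermodynamically favoured E isomer.

Step 9
Reactants: 12 3-methoxy-2-{3-methoxy-4-[(triisopropylsilyl)oxy]benzyl}-4-[(triisopropylsilyl)oxy]benzaldehyde; 15 (E)-4-acetoxybut-2-enal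
Product: 17 [(1S,2R,3S,4S)-3-formyl-4-hydroxy-8-methoxy-1-{3-methoxy-4-[(triisopropylsilyl)oxy]phenyl}-7-[(triisopropylsilyl)oxy]-1,2,3,4-tetrahydronaphthalen-2-yl]methyl acetate, via outward dienol 16 (not isolated)
Conditions: Ti(OiPr)4 (2 equiv), TADDOL (2.2 equiv; ligand enantiomer chosen for (1S,2R,3S,4S)-17), PhMe, rt, i-PrOH removed in vacuo; then 12, 15 (3 equiv), degassed PhMe, hν 366 nm, 0 °C → rt; aqueous work-up
Reagents that add atoms: none
Why: The n,π*-excited aldehyde of 12 abstracts a hydrogen from the doubly benzylic CH2 through a six-membered transition state (1,5-H shift), and the resulting biradical relaxes to dienol 16 with hydroxyl and guaiacyl both turned outward, which titanium holds as its dienolate. The closest known reaction type is the titanium-alkoxide-promoted photoenolisation/Diels–Alder reaction of electron-rich 2-alkylbenzaldehydes with enones and enals, together with its TADDOLate-mediated enantioselective variant. Six-membered ring B closes by an intermolecular, concerted, suprafacial [4+2] cycloaddition that forms C1–C2 and C3–C4 and rearomatises ring A. C1 and C4 come out cis because both diene substituents are outward, C3 is cis to them because the titanium-bound formyl group reacts endo, C2 is trans to C3 and hence trans to the C1 aryl because the E geometry of 15 is carried over, and the absolute sense at C1/C2 is set by the C2-symmetric TADDOLate, which blocks one face of the titanium-bridged dienol–enal assembly. The step needs ortho regiochemistry, endo approach and the outward dienol: the donor hydroxyl at C4 (largest HOMO coefficient at C1) and the titanium bridge between dienol oxygen and enal carbonyl should provide the first two, and the small, out-of-plane 8-OMe group should still let the aryl sit outward, while the inward position is blocked by the enol C–H.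

Step 10
Reactants: 17 [(1S,2R,3S,4S)-3-formyl-4-hydroxy-8-methoxy-1-{3-methoxy-4-[(triisopropylsilyl)oxy]phenyl}-7-[(triisopropylsilyl)oxy]-1,2,3,4-tetrahydronaphthalen-2-yl]methyl acetate
Product: 19 [(1S,2R)-3-formyl-8-methoxy-1-{3-methoxy-4-[(triisopropylsilyl)oxy]phenyl}-7-[(triisopropylsilyl)oxy]-1,2-dihydronaphthalen-2-yl]methyl acetate, via C4 mesylate 18 (not isolated)
Conditions: MsCl, Et3N, CH2Cl2, 0 °C → rt
Reagents that add atoms: none
Why: Aldol-type dehydration by mesylation and E1cB elimination: the benzylic C4 sulfonate (activated by the para silyloxy group) is expelled with loss of the acidic C3–H under Et3N, giving the ring-A-conjugated enal, erasing C3/C4 and leaving C1 and C2 untouched because no base strong enough to deprotonate C2 is present.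

Step 11
Reactants: 19 [(1S,2R)-3-formyl-8-methoxy-1-{3-methoxy-4-[(triisopropylsilyl)oxy]phenyl}-7-[(triisopropylsilyl)oxy]-1,2-dihydronaphthalen-2-yl]methyl acetate
Product: 20 [(1S,2R)-3-formyl-7-hydroxy-1-(4-hydroxy-3-methoxyphenyl)-8-methoxy-1,2-dihydronaphthalen-2-yl]methyl acetate
Conditions: TBAF (2.5 equiv), AcOH (3 equiv), THF, 0 °C
Reagents that add atoms: none
Why: Fluoride-induced cleavage of both aryl silyl ethers (Si–O exchanged for Si–F), buffered with acetic acid so that the phenoxides are protonated at once and neither the acetate nor the enal with its γ-stereocentre C2 meets a strong base.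

Compound list
1 | 2-methoxybenzene-1,3-diol (2-methoxyresorcinol) | COc1c(O)cccc1O | starting material
2 | (2,4-dihydroxy-3-methoxybenzylidene)dimethyliminium chloride | COc1c(O)ccc(C=[N+](C)C)c1O.[Cl-] | intermediate (not isolated)
3 | 2,4-dihydroxy-3-methoxybenzaldehyde | COc1c(O)ccc(C=O)c1O | intermediate
4 | 2-hydroxy-3-methoxy-4-[(triisopropylsilyl)oxy]benzaldehyde | COc1c(O[Si](C(C)C)(C(C)C)C(C)C)ccc(C=O)c1O | intermediate
5 | 2-formyl-6-methoxy-5-[(triisopropylsilyl)oxy]phenyl trifluoromethanesulfonate | COc1c(O[Si](C(C)C)(C(C)C)C(C)C)ccc(C=O)c1OS(=O)(=O)C(F)(F)F | intermediate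
6 | vanillin (4-hydroxy-3-methoxybenzaldehyde) | COc1cc(C=O)ccc1O | starting material
7 | 3-methoxy-4-[(triisopropylsilyl)oxy]benzaldehyde | COc1cc(C=O)ccc1O[Si](C(C)C)(C(C)C)C(C)C | intermediate
8 | {3-methoxy-4-[(triisopropylsilyl)oxy]phenyl}methanol | COc1cc(CO)ccc1O[Si](C(C)C)(C(C)C)C(C)C | intermediate
9 | 3-methoxy-4-[(triisopropylsilyl)oxy]benzyl chlorosulfite | COc1cc(COS(=O)Cl)ccc1O[Si](C(C)C)(C(C)C)C(C)C | intermediate (not isolated)
10 | [4-(chloromethyl)-2-methoxyphenoxy]triisopropylsilane | COc1cc(CCl)ccc1O[Si](C(C)C)(C(C)C)C(C)C | intermediate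
11 | {3-methoxy-4-[(triisopropylsilyl)oxy]benzyl}zinc chloride | COc1cc(C[Zn]Cl)ccc1O[Si](C(C)C)(C(C)C)C(C)C | intermediate (not isolated)
12 | 3-methoxy-2-{3-methoxy-4-[(triisopropylsilyl)oxy]benzyl}-4-[(triisopropylsilyl)oxy]benzaldehyde | COc1cc(Cc2c(C=O)ccc(O[Si](C(C)C)(C(C)C)C(C)C)c2OC)ccc1O[Si](C(C)C)(C(C)C)C(C)C | intermediate
13 | (Z)-but-2-ene-1,4-diyl diacetate | CC(=O)OC/C=C\COC(C)=O | starting material
14 | (E)-but-2-enal (crotonaldehyde) | C/C=C/C=O | starting material
15 | (E)-4-acetoxybut-2-enal | CC(=O)OC/C=C/C=O | intermediate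
16 | photoenol of 12: ring A as a cyclohexa-1,3-diene with exocyclic =CH(OH) at C4a (E; OH outward) and exocyclic =CH(aryl) at C8a (aryl outward and cis to C8–OMe; Z by CIP only because C8 carries OMe) | O/C=C1\C=CC(O[Si](C(C)C)(C(C)C)C(C)C)=C(OC)/C1=C\c1ccc(O[Si](C(C)C)(C(C)C)C(C)C)c(OC)c1 | intermediate (not isolated)
17 | [(1S,2R,3S,4S)-3-formyl-4-hydroxy-8-methoxy-1-{3-methoxy-4-[(triisopropylsilyl)oxy]phenyl}-7-[(triisopropylsilyl)oxy]-1,2,3,4-tetrahydronaphthalen-2-yl]methyl acetate (aryl, formyl and hydroxyl cis; acetoxymethyl trans) | COc1cc([C@H]2c3c(ccc(O[Si](C(C)C)(C(C)C)C(C)C)c3OC)[C@@H](O)[C@@H](C=O)[C@@H]2COC(C)=O)ccc1O[Si](C(C)C)(C(C)C)C(C)C | intermediate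
18 | [(1S,2R,3S,4S)-3-formyl-8-methoxy-1-{3-methoxy-4-[(triisopropylsilyl)oxy]phenyl}-4-[(methylsulfonyl)oxy]-7-[(triisopropylsilyl)oxy]-1,2,3,4-tetrahydronaphthalen-2-yl]methyl acetate | COc1cc([C@H]2c3c(ccc(O[Si](C(C)C)(C(C)C)C(C)C)c3OC)[C@@H](OS(C)(=O)=O)[C@@H](C=O)[C@@H]2COC(C)=O)ccc1O[Si](C(C)C)(C(C)C)C(C)C | intermediate (not isolated)
19 | [(1S,2R)-3-formyl-8-methoxy-1-{3-methoxy-4-[(triisopropylsilyl)oxy]phenyl}-7-[(triisopropylsilyl)oxy]-1,2-dihydronaphthalen-2-yl]methyl acetate | COc1cc([C@H]2c3c(ccc(O[Si](C(C)C)(C(C)C)C(C)C)c3OC)C=C(C=O)[C@@H]2COC(C)=O)ccc1O[Si](C(C)C)(C(C)C)C(C)C | intermediate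
20 | [(1S,2R)-3-formyl-7-hydroxy-1-(4-hydroxy-3-methoxyphenyl)-8-methoxy-1,2-dihydronaphthalen-2-yl]methyl acetate (1,2-trans) | COc1cc([C@H]2c3c(ccc(O)c3OC)C=C(C=O)[C@@H]2COC(C)=O)ccc1O | target

Total step count: 11. Longest linear sequence: 7 steps (1, 2, 3, 7, 9, 10, 11; the vanillin branch 4, 5, 6, 7, 9, 10, 11 is equally long).

Steps most likely to fail

Risk 1, step 9. The chiral titanium complex may discriminate poorly between the two faces of the templated dienol–enal pair, because the acyclic enal binds through a single carbonyl. Reketonisation of the dienol before it is trapped, or partial E→Z photoisomerisation of the enal, could also erode the result. The fallback sets out from 12 and 15 and gives up asymmetric induction in favour of resolution. The cycloaddition is run with Ti(OiPr)4 alone under 366 nm light, which keeps the template (ortho, endo, outward dienol) and should give 17 as a racemate with the mirror-image adduct F1. The mixture is dehydrated with MsCl/Et3N as in step 10, passing through 18 and the mirror-image mesylate F2, to give 19 together with the mirror-image enal F3. The enantiomers are separated by preparative chromatography on a polysaccharide-carbamate chiral stationary phase (SFC or HPLC), chosen at this stage because the enal is stable and strongly UV-active. The fallback returns to the route at 19.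

Risk 2, step 7. The benzylic zinc reagent may add to the ortho formyl group, or transmetalation at the doubly ortho-substituted aryl–palladium species may be slow enough for Wurtz-type homocoupling of the benzyl partner to take over. The fallback sets out from 10 and replaces zinc by boron, which is inert toward the aldehyde. Palladium-catalysed Miyaura borylation of the benzylic chloride (B2pin2, Pd(dba)2, tris(4-methoxyphenyl)phosphine, KOAc, toluene, 50 °C) should give the benzyl pinacol boronate F4. An sp3–sp2 Suzuki–Miyaura coupling of it with triflate 5 (Pd(OAc)2/SPhos, K3PO4, toluene/H2O, 80 °C) returns to the route at 12.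

Risk 3, step 11. During fluoride treatment a basic species may deprotonate C2 (γ to the enal), leading to epimerisation or to loss of acetate and aromatisation to the naphthalene. The fallback sets out from 17 and removes the silyl groups before the enal exists, using acidic instead of basic fluoride. HF·pyridine in THF/pyridine (0 °C → rt) should give the bis-phenol aldol F5. Its C4 carbinol, now para to a free phenol, should lose water under catalytic PPTS in CH2Cl2 at rt through a quinone-methide-stabilised cation (E1) and give the conjugated enal. The fallback returns to the route at 20.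

Further compounds
F1 | step 9 | [(1R,2S,3R,4R)-3-formyl-4-hydroxy-8-methoxy-1-{3-methoxy-4-[(triisopropylsilyl)oxy]phenyl}-7-[(triisopropylsilyl)oxy]-1,2,3,4-tetrahydronaphthalen-2-yl]methyl acetate (enantiomer of 17) | COc1cc([C@@H]2c3c(ccc(O[Si](C(C)C)(C(C)C)C(C)C)c3OC)[C@H](O)[C@H](C=O)[C@H]2COC(C)=O)ccc1O[Si](C(C)C)(C(C)C)C(C)C
F2 | step 9 | [(1R,2S,3R,4R)-3-formyl-8-methoxy-1-{3-methoxy-4-[(triisopropylsilyl)oxy]phenyl}-4-[(methylsulfonyl)oxy]-7-[(triisopropylsilyl)oxy]-1,2,3,4-tetrahydronaphthalen-2-yl]methyl acetate (enantiomer of 18) | COc1cc([C@@H]2c3c(ccc(O[Si](C(C)C)(C(C)C)C(C)C)c3OC)[C@H](OS(C)(=O)=O)[C@H](C=O)[C@H]2COC(C)=O)ccc1O[Si](C(C)C)(C(C)C)C(C)C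
F3 | step 9 | [(1R,2S)-3-formyl-8-methoxy-1-{3-methoxy-4-[(triisopropylsilyl)oxy]phenyl}-7-[(triisopropylsilyl)oxy]-1,2-dihydronaphthalen-2-yl]methyl acetate (enantiomer of 19) | COc1cc([C@@H]2c3c(ccc(O[Si](C(C)C)(C(C)C)C(C)C)c3OC)C=C(C=O)[C@H]2COC(C)=O)ccc1O[Si](C(C)C)(C(C)C)C(C)C
F4 | step 7 | 2-{3-methoxy-4-[(triisopropylsilyl)oxy]benzyl}-4,4,5,5-tetramethyl-1,3,2-dioxaborolane | COc1cc(CB2OC(C)(C)C(C)(C)O2)ccc1O[Si](C(C)C)(C(C)C)C(C)C
F5 | step 11 | [(1S,2R,3S,4S)-3-formyl-4,7-dihydroxy-1-(4-hydroxy-3-methoxyphenyl)-8-methoxy-1,2,3,4-tetrahydronaphthalen-2-yl]methyl acetate | COc1cc([C@H]2c3c(ccc(O)c3OC)[C@@H](O)[C@@H](C=O)[C@@H]2COC(C)=O)ccc1O
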